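The route rests on the C6–C7 disconnection. C7 is the β-carbon of the lactone ring (C7–C11–C12–O–C8) and also a member of the cyclopentane C5–C6–C7–C8–C9. A C6 radical adding to a butenolide of fixed C8 configuration therefore closes the spiro cyclopentane and sets C7 in one operation, because two fused five-membered rings can only be cis. The precursor is a carvone-derived cyclohexene whose quaternary C5 carries an iodomethyl group (C6) and the CH2–butenolide arm (C9–C8), with C2 and C3 already oxygenated as silyl ethers. Lactone methylenation, C14 hydroxylation, angeloylation and desilylation follow.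

Key step: step 19

Remark on labels: spiro carbon C5; cyclohexene C10(C14)=C1–C2–C3–C4(C15)–C5; cyclopentane C5–C6–C7–C8–C9; lactone C7–C11(=C13)–C12(=O)–O–C8; the target is 2S,3S,4R,5R,7R,8R in these labels; TBS = tert-butyldimethylsilyl.

Remark on the precursor: its configurations were re-derived from the target (lactone oxygen cis to C10, C9 cis to the C3 oxygen and trans to C15) and needed no correction. The one change is that the C2 oxygen is installed before the cyclisation and carried as a second silyl ether on the same skeleton. This avoids a C–H oxidation once the methylene lactone and angelate are present, shields the ring alkene when the vinyl group is cleaved, and removes the C2 hydrogen on the face of the C6 radical.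

Step 1
Reactants: 1 (R)-carvone
Product: 2 (5R,6S)-6-methylcarvone
Conditions: LiN(iPr)2, THF, −78 °C; MeI, −78 → 0 °C
Reagents that add atoms: iodomethane CI
Why: Kinetic deprotonation gives the cross-conjugated enolate, and its alkylation (enolate alkylation) should place the new methyl (C15) trans to the neighbouring isopropenyl group, the minor cis epimer being separable or equilibrated with base.

Step 2
Reactants: 2 (5R,6S)-6-methylcarvone
Product: 4 (1R,6S)-4,6-dimethyl-5-oxocyclohex-3-en-1-yl acetate, via methoxy hydroperoxide 3 (not isolated)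
Conditions: O3, CH2Cl2/MeOH, −78 °C; then Ac2O, Et3N, DMAP (cat.), 0 → 40 °C
Reagents that add atoms: ozone [O-][O+]=O; methanol CO
Why: Ozone attacks the electron-rich isopropenyl group rather than the enone, methanol traps the carbonyl oxide, and acetylation of the hydroperoxide triggers a Criegee rearrangement in which the ring carbon migrates to oxygen with retention, so the carvone stereocentre becomes the C3 carbinol centre unchanged.

Step 3
Reactants: 4 enone acetate
Product: 5 (5R,6S)-5-hydroxy-2,6-dimethylcyclohex-2-en-1-one
Conditions: K2CO3, MeOH, 0 °C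
Reagents that add atoms: none
Why: Mild transesterification (methanolysis) removes the acetate, and the low temperature and short contact time should keep the β-hydroxy enone from eliminating towards the phenol.

Step 4
Reactants: 5 hydroxy enone
Product: 6 (5R,6S)-5-(tert-butyldimethylsilyloxy)-2,6-dimethylcyclohex-2-en-1-one
Conditions: TBSCl, imidazole, DMF, 23 °C
Reagents that add atoms: tert-butyldimethylsilyl chloride CC(C)(C)[Si](C)(C)Cl
Why: Standard silylation of a secondary alcohol gives a C3 ether that tolerates the base, hydride, acid and radical steps ahead.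

Step 5
Reactants: 6 silyloxy enone; 7 ethyl (trimethylsilyl)acetate
Product: 8 ethyl (E)-dienoate
Conditions: 7, LiN(iPr)2, THF, −78 °C; then 6, −78 → 0 °C
Reagents that add atoms: none
Why: In this Peterson olefination the lithiated silyl ester adds 1,2 to the hindered enone faster than it enolises it and the β-silyl alkoxide eliminates spontaneously; the E isomer (ester on the C4 side, away from the C14 methyl) should dominate on steric grounds and is purified by chromatography.

Step 6
Reactants: 8 ethyl (E)-dienoate
Product: 9 (E)-dienyl alcohol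
Conditions: iBu2AlH, CH2Cl2, −78 °C
Reagents that add atoms: none
Why: 1,2-Reduction of the conjugated ester by the aluminium hydride gives the primary allylic alcohol and leaves the silyl ether and the diene untouched.

Step 7
Reactants: 9 (E)-dienyl alcohol; 10 triethyl orthoacetate
Product: 11 C5-quaternary vinyl ester
Conditions: 10 (excess), EtCO2H (cat.), 140 °C, EtOH distilled off
Reagents that add atoms: none
Why: Johnson–Claisen rearrangement through a chair [3,3] shift forms the C5–C9 bond; 1,3-allylic strain with the exocyclic CH2O arm holds the C15 methyl axial, so the bond should form on the face of C5 opposite that methyl, placing C9 trans to C15 and cis to the C3 oxygen and leaving the vinyl group as the C6 precursor.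

Step 8
Reactants: 11 C5-quaternary vinyl ester
Product: 12 C2 enone
Conditions: CrO3, 3,5-dimethylpyrazole, CH2Cl2, −20 °C
Reagents that add atoms: chromium trioxide O=[Cr](=O)=O
Why: Allylic oxidation with the CrO3–dimethylpyrazole complex should take the only ring methylene next to the trisubstituted alkene (C2), since the vinyl group has no allylic hydrogen and the C14 methyl is far less reactive.

Step 9
Reactants: 12 C2 enone
Product: 13 C2 allylic alcohol
Conditions: NaBH4, CeCl3·7H2O, MeOH, −78 °C
Reagents that add atoms: none
Why: Luche reduction is 1,2-selective, and axial hydride delivery to the enone with the C3 silyloxy group equatorial should give the equatorial C2 alcohol, trans to the C3 oxygen (C2 S).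

Step 10
Reactants: 13 C2 allylic alcohol
Product: 14 C2,C3-bis(silyl ether) ester
Conditions: TBSOTf, 2,6-lutidine, CH2Cl2, −78 → 0 °C
Reagents that add atoms: tert-butyldimethylsilyl triflate CC(C)(C)[Si](C)(C)OS(=O)(=O)C(F)(F)F
Why: Silylation with the reactive triflate protects the hindered secondary allylic alcohol, so both ring oxygens carry the same group and can be released together at the end.

Step 11
Reactants: 14 bis(silyl ether) ester
Product: 15 C8 aldehyde
Conditions: iBu2AlH (1.1 equiv), CH2Cl2, −78 °C
Reagents that add atoms: none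
Why: Partial ester reduction stops at the aluminium hemiacetal at −78 °C, helped by the adjacent quaternary centre, and releases the aldehyde on work-up.

Step 12
Reactants: 15 C8 aldehyde; 16 methyl propiolate
Product: 17 propargylic alcohols (both C8 epimers)
Conditions: 16, LiN(SiMe3)2, THF, −78 °C; then 15, −78 °C; aq. NH4Cl
Reagents that add atoms: none
Why: Acetylide addition of lithiated methyl propiolate to the aldehyde at −78 °C joins C8 to C7; the C8 configuration is not controlled here and is corrected by the next two steps.

Step 13
Reactants: 17 propargylic alcohols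
Product: 18 ynone ester
Conditions: Dess–Martin periodinane, NaHCO3, CH2Cl2, 0 → 23 °C
Reagents that add atoms: none
Why: Dess–Martin oxidation converts both epimers to one ynone under buffered, non-nucleophilic conditions that spare this strong Michael acceptor.

Step 14
Reactants: 18 ynone ester
Product: 19 (8R)-propargylic alcohol
Conditions: (R)-Alpine-Borane [B-isopinocampheyl-9-borabicyclo[3.3.1]nonane from (+)-α-pinene], THF (concentrated), 23 °C; then HOCH2CH2NH2, Et2O
Reagents that add atoms: none
Why: Midland reduction transfers hydride through a cyclic transition state in which the slim alkynyl group takes the small-substituent position, so the reagent alone should set C8 as R irrespective of the distant ring centres, as is established for 4-oxo-2-alkynoates.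

Step 15
Reactants: 19 (8R)-propargylic alcohol
Product: 21 vinyl butenolide, via Z-hydroxy ester 20 (not isolated)
Conditions: H2 (1 atm), Lindlar catalyst (Pd on CaCO3, poisoned with Pb(OAc)2), quinoline, EtOAc, 23 °C; then PPTS (cat.), CH2Cl2
Reagents that add atoms: none
Why: Lindlar semihydrogenation gives the Z-enoate, whose C8 hydroxyl closes onto the ester (lactonisation) to the butenolide, while the hindered vinyl group and the ring alkene react far more slowly on the poisoned catalyst.

Step 16
Reactants: 21 vinyl butenolide
Product: 23 C6 aldehyde, via vicinal diol 22 (not isolated)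
Conditions: K2OsO4·2H2O (cat.), N-methylmorpholine N-oxide, acetone/H2O, 0 → 23 °C; then NaIO4, THF/H2O
Reagents that add atoms: N-methylmorpholine N-oxide C[N+]1([O-])CCOCC1
Why: Catalytic dihydroxylation followed by periodate cleavage (Lemieux–Johnson-type sequence) should select the monosubstituted vinyl group, because the ring alkene is trisubstituted and flanked by the quaternary C5 and the C2 silyl ether and the butenolide alkene is electron-poor.

Step 17
Reactants: 23 C6 aldehyde
Product: 24 C6 neopentyl alcohol
Conditions: NaBH4, CeCl3·7H2O, MeOH/THF, −40 °C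
Reagents that add atoms: none
Why: Under Luche conditions at low temperature the aldehyde is reduced 1,2 much faster than borohydride adds to the butenolide, and the alcohol is taken on at once.

Step 18
Reactants: 24 C6 neopentyl alcohol
Product: 25 iodomethyl butenolide (cyclisation precursor)
Conditions: PPh3, I2, imidazole, toluene, 23 → 80 °C
Reagents that add atoms: iodine II
Why: Appel-type iodination forms the alkoxyphosphonium salt at room temperature and iodide displaces it on warming; C5 has no hydrogen, so elimination cannot compete.

Step 19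
Reactants: 25 iodomethyl butenolide
Product: 26 cis-fused spiro lactone
Conditions: (Me3Si)3SiH (syringe pump), AIBN (cat.), toluene (0.01 M), 85 °C
Reagents that add atoms: none
Why: Iodine abstraction from 25 by the tris(trimethylsilyl)silyl radical gives the primary C6 radical, which adds to C7, the β-carbon of the butenolide, and the resulting lactone α-radical at C11 takes hydrogen from the silane and carries the chain. The closest known reaction type is the reductive 5-exo-trig radical conjugate cyclisation of alkyl iodides onto butenolides (intramolecular Giese reaction). The closure is 5-exo-trig and forms the cyclopentane C5–C6–C7–C8–C9, fused along C7–C8 to the existing lactone ring. C7 is the only new stereocentre and is controlled by C8, set in step 14: the two five-membered rings can only be cis-fused, so the C6–C7 bond forms on the lactone face that carries C9. The step needs attack at C7 to win over attack at C11, over three-membered closure onto the C10=C1 alkene (which would lead to vinyl migration) and over direct reduction of the C6 radical. This is secured by the polarity match of the nucleophilic primary radical with the electron-poor C7, by the quaternary C5 holding both arms together, by the C2 silyl ether leaving no allylic hydrogen on the radical's face, and by slow addition of a weak hydrogen donor at high dilution.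

Step 20
Reactants: 26 cis-fused spiro lactone
Product: 29 α-methylene lactone, via Mannich base 27 (not isolated), via trimethylammonium iodide 28 (not isolated)
Conditions: LiN(iPr)2, THF, −78 °C; Me2N=CH2+ I−, −78 → 23 °C; then MeI, THF/MeOH; then aq. NaHCO3, CH2Cl2
Reagents that add atoms: N,N-dimethylmethyleneiminium iodide (Eschenmoser's salt) C=[N+](C)C.[I-]
Why: The lactone enolate at C11, the only acidic site, undergoes a Mannich reaction with Eschenmoser's salt, and quaternisation followed by Hofmann-type elimination installs the C11=C13 methylene without touching C7 or C8.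

Step 21
Reactants: 29 α-methylene lactone
Product: 30 C14 allylic alcohol
Conditions: SeO2 (cat.), tBuOOH, CH2Cl2, 23 °C
Reagents that add atoms: tert-butyl hydroperoxide CC(C)(C)OO
Why: SeO2 allylic hydroxylation (ene reaction then [2,3] shift) oxidises the position attached to the more substituted alkene carbon C10, where C14 is the only carbon bearing hydrogen, and the electron-poor methylene lactone should stay inert.

Step 22
Reactants: 30 C14 allylic alcohol; 31 angelic acid
Product: 33 bis(silyl ether) angelate, via mixed anhydride 32 (not isolated)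
Conditions: 31, 2,4,6-trichlorobenzoyl chloride, Et3N, toluene, 23 °C; then 30, 75 °C
Reagents that add atoms: none
Why: Yamaguchi-type mixed-anhydride acylation without a nucleophilic catalyst lets the primary alcohol attack the less hindered angeloyl carbonyl and should avoid the Z-to-E isomerisation to the tiglate that amine-catalysed acylations cause.

Step 23
Reactants: 33 bis(silyl ether) angelate
Product: 34 CNP0224912.1 (target)
Conditions: HF·pyridine, THF/pyridine, 0 → 23 °C
Reagents that add atoms: none
Why: Buffered fluoride desilylation cleaves both secondary silyl ethers under mildly acidic conditions that the methylene lactone, the allylic angelate and the trans-diol should tolerate.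

Compound list
1 | (R)-carvone | CC1=CC[C@@H](C(C)=C)CC1=O | starting material
2 | (5R,6S)-2,6-dimethyl-5-(prop-1-en-2-yl)cyclohex-2-en-1-one (methyl trans to isopropenyl) | CC1=CC[C@@H](C(C)=C)[C@H](C)C1=O | intermediate
3 | methoxy hydroperoxide of 2 (2-hydroperoxy-2-methoxypropan-2-yl in place of isopropenyl) | CC1=CC[C@@H](C(C)(OC)OO)[C@H](C)C1=O | intermediate (not isolated)
4 | (1R,6S)-4,6-dimethyl-5-oxocyclohex-3-en-1-yl acetate | CC1=CC[C@@H](OC(C)=O)[C@H](C)C1=O | intermediate
5 | (5R,6S)-5-hydroxy-2,6-dimethylcyclohex-2-en-1-one | CC1=CC[C@@H](O)[C@H](C)C1=O | intermediate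
6 | (5R,6S)-5-(tert-butyldimethylsilyloxy)-2,6-dimethylcyclohex-2-en-1-one | CC1=CC[C@@H](O[Si](C)(C)C(C)(C)C)[C@H](C)C1=O | intermediate
7 | ethyl (trimethylsilyl)acetate | CCOC(=O)C[Si](C)(C)C | starting material
8 | ethyl (E)-2-[5-(TBS-oxy)-2,6-dimethylcyclohex-2-en-1-ylidene]acetate (ester on the C4 side; C3 silyloxy trans to C15) | CCOC(=O)/C=C1/C(C)=CC[C@@H](O[Si](C)(C)C(C)(C)C)[C@@H]1C | intermediate
9 | (E)-2-[5-(TBS-oxy)-2,6-dimethylcyclohex-2-en-1-ylidene]ethanol | OC/C=C1/C(C)=CC[C@@H](O[Si](C)(C)C(C)(C)C)[C@@H]1C | intermediate
10 | triethyl orthoacetate | CC(OCC)(OCC)OCC | starting material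
11 | ethyl ester with quaternary C5 bearing vinyl (C6 precursor) and CH2CO2Et (C9–C8); C9 cis to the C3 silyloxy group and trans to C15 | CCOC(=O)C[C@@]1(C=C)C(C)=CC[C@@H](O[Si](C)(C)C(C)(C)C)[C@@H]1C | intermediate
12 | C2 enone of 11 (C2=O conjugated with C1=C10) | CCOC(=O)C[C@@]1(C=C)C(C)=CC(=O)[C@@H](O[Si](C)(C)C(C)(C)C)[C@@H]1C | intermediate
13 | C2 allylic alcohol (C2 hydroxyl trans to the C3 silyloxy group) | CCOC(=O)C[C@@]1(C=C)C(C)=C[C@H](O)[C@@H](O[Si](C)(C)C(C)(C)C)[C@@H]1C | intermediate
14 | C2,C3-bis(TBS ether) ethyl ester | CCOC(=O)C[C@@]1(C=C)C(C)=C[C@H](O[Si](C)(C)C(C)(C)C)[C@@H](O[Si](C)(C)C(C)(C)C)[C@@H]1C | intermediate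
15 | C8 aldehyde (C5–CH2–CHO arm) | O=CC[C@@]1(C=C)C(C)=C[C@H](O[Si](C)(C)C(C)(C)C)[C@@H](O[Si](C)(C)C(C)(C)C)[C@@H]1C | intermediate
16 | methyl propiolate | C#CC(=O)OC | starting material
17 | methyl 4-hydroxyalk-2-ynoate, both C8 epimers | COC(=O)C#CC(O)C[C@@]1(C=C)C(C)=C[C@H](O[Si](C)(C)C(C)(C)C)[C@@H](O[Si](C)(C)C(C)(C)C)[C@@H]1C | intermediate
18 | methyl 4-oxoalk-2-ynoate (C8 ketone) | COC(=O)C#CC(=O)C[C@@]1(C=C)C(C)=C[C@H](O[Si](C)(C)C(C)(C)C)[C@@H](O[Si](C)(C)C(C)(C)C)[C@@H]1C | intermediate
19 | (8R)-methyl 4-hydroxyalk-2-ynoate | COC(=O)C#C[C@H](O)C[C@@]1(C=C)C(C)=C[C@H](O[Si](C)(C)C(C)(C)C)[C@@H](O[Si](C)(C)C(C)(C)C)[C@@H]1C | intermediate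
20 | (8R)-methyl (Z)-4-hydroxyalk-2-enoate | COC(=O)/C=C\[C@H](O)C[C@@]1(C=C)C(C)=C[C@H](O[Si](C)(C)C(C)(C)C)[C@@H](O[Si](C)(C)C(C)(C)C)[C@@H]1C | intermediate (not isolated)
21 | (8R)-butenolide with C5 vinyl group | O=C1C=C[C@@H](C[C@@]2(C=C)C(C)=C[C@H](O[Si](C)(C)C(C)(C)C)[C@@H](O[Si](C)(C)C(C)(C)C)[C@@H]2C)O1 | intermediate
22 | 1,2-diol from the vinyl group of 21 | O=C1C=C[C@@H](C[C@@]2(C(O)CO)C(C)=C[C@H](O[Si](C)(C)C(C)(C)C)[C@@H](O[Si](C)(C)C(C)(C)C)[C@@H]2C)O1 | intermediate (not isolated)
23 | butenolide with C5 formyl group (C6 aldehyde) | O=C1C=C[C@@H](C[C@@]2(C=O)C(C)=C[C@H](O[Si](C)(C)C(C)(C)C)[C@@H](O[Si](C)(C)C(C)(C)C)[C@@H]2C)O1 | intermediate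
24 | butenolide with C5 hydroxymethyl group | O=C1C=C[C@@H](C[C@@]2(CO)C(C)=C[C@H](O[Si](C)(C)C(C)(C)C)[C@@H](O[Si](C)(C)C(C)(C)C)[C@@H]2C)O1 | intermediate
25 | C5-quaternary iodomethyl butenolide with C2 and C3 TBS ethers (cyclisation precursor) | O=C1C=C[C@@H](C[C@@]2(CI)C(C)=C[C@H](O[Si](C)(C)C(C)(C)C)[C@@H](O[Si](C)(C)C(C)(C)C)[C@@H]2C)O1 | intermediate
26 | cis-fused spiro γ-lactone without the C13 methylene (7R,8R; lactone oxygen cis to C10) | C1C(=O)O[C@@H]2C[C@@]3(C[C@H]12)C(C)=C[C@H](O[Si](C)(C)C(C)(C)C)[C@@H](O[Si](C)(C)C(C)(C)C)[C@@H]3C | intermediate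
27 | C11 dimethylaminomethyl lactone | CN(C)CC1C(=O)O[C@@H]2C[C@@]3(C[C@H]12)C(C)=C[C@H](O[Si](C)(C)C(C)(C)C)[C@@H](O[Si](C)(C)C(C)(C)C)[C@@H]3C | intermediate (not isolated)
28 | C11 trimethylammoniomethyl lactone iodide | C[N+](C)(C)CC1C(=O)O[C@@H]2C[C@@]3(C[C@H]12)C(C)=C[C@H](O[Si](C)(C)C(C)(C)C)[C@@H](O[Si](C)(C)C(C)(C)C)[C@@H]3C.[I-] | intermediate (not isolated)
29 | α-methylene lactone with C2 and C3 TBS ethers | C=C1C(=O)O[C@@H]2C[C@@]3(C[C@H]12)C(C)=C[C@H](O[Si](C)(C)C(C)(C)C)[C@@H](O[Si](C)(C)C(C)(C)C)[C@@H]3C | intermediate
30 | C14 allylic alcohol | C=C1C(=O)O[C@@H]2C[C@@]3(C[C@H]12)C(CO)=C[C@H](O[Si](C)(C)C(C)(C)C)[C@@H](O[Si](C)(C)C(C)(C)C)[C@@H]3C | intermediate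
31 | angelic acid, (Z)-2-methylbut-2-enoic acid | C/C=C(/C)C(=O)O | starting material
32 | angelic 2,4,6-trichlorobenzoic anhydride | C/C=C(/C)C(=O)OC(=O)c1c(Cl)cc(Cl)cc1Cl | intermediate (not isolated)
33 | C14 angelate with C2 and C3 TBS ethers | C=C1C(=O)O[C@@H]2C[C@@]3(C[C@H]12)C(COC(=O)/C(C)=C\C)=C[C@H](O[Si](C)(C)C(C)(C)C)[C@@H](O[Si](C)(C)C(C)(C)C)[C@@H]3C | intermediate
34 | CNP0224912.1 (2S,3S,4R,5R,7R,8R; C14 angelate, trans-2,3-diol, α-methylene lactone) | C=C1C(=O)O[C@@H]2C[C@@]3(C[C@H]12)C(COC(=O)/C(C)=C\C)=C[C@H](O)[C@@H](O)[C@@H]3C | target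

Total step count: 23. Longest linear sequence: 23 steps, from (R)-carvone 1 to target 34.

Steps most likely to fail

Step 19 (key step). Hydrogen transfer to the C6 radical may outrun cyclisation, or the radical may be diverted onto the neighbouring C10=C1 alkene. The fallback sets out from 25 and comes back at 26 without a hydrogen-atom donor. It is a nickel-mediated reductive conjugate addition (NiCl2·6H2O, Zn powder, pyridine, 60 °C; zerovalent nickel forms in the flask), in which an alkylnickel species adds to C7 and the metal enolate is protonated on work-up. It makes no new compound (F0).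

Step 7. Facial discrimination at C5 may be weak at 140 °C, or the acid may ionise the dienylic alcohol. The fallback sets out from 9 and comes back at 11 through an Ireland–Claisen rearrangement near room temperature. Acetylation (Ac2O, pyridine) gives the allylic acetate F1. LiN(SiMe3)2 with Me3SiCl in THF at −78 °C gives the trimethylsilyl ketene acetal F2, which rearranges on warming to 23–50 °C to the trimethylsilyl ester F3. Aqueous work-up gives the carboxylic acid F4, and EtI with K2CO3 in DMF returns ester 11.

Step 18. Displacement at the neopentyl carbon may be slow, so that prolonged heating with imidazole epimerises C8 or lets the free alcohol add to the butenolide. The fallback sets out from 24 and comes back at 25 with the activation and the substitution separated. Tf2O and pyridine in CH2Cl2 at −40 °C give the neopentyl triflate F5, which is displaced by Bu4NI in benzene at 23–40 °C.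

Further compounds
F0 | step 19 | none | none
F1 | step 7 | allylic acetate of 9 | CC(=O)OC/C=C1/C(C)=CC[C@@H](O[Si](C)(C)C(C)(C)C)[C@@H]1C
F2 | step 7 | trimethylsilyl ketene acetal of F1 | C=C(O[Si](C)(C)C)OC/C=C1/C(C)=CC[C@@H](O[Si](C)(C)C(C)(C)C)[C@@H]1C
F3 | step 7 | trimethylsilyl ester of the rearranged acid | C[Si](C)(C)OC(=O)C[C@@]1(C=C)C(C)=CC[C@@H](O[Si](C)(C)C(C)(C)C)[C@@H]1C
F4 | step 7 | carboxylic acid corresponding to ester 11 | OC(=O)C[C@@]1(C=C)C(C)=CC[C@@H](O[Si](C)(C)C(C)(C)C)[C@@H]1C
F5 | step 18 | neopentyl triflate of 24 | O=C1C=C[C@@H](C[C@@]2(COS(=O)(=O)C(F)(F)F)C(C)=C[C@H](O[Si](C)(C)C(C)(C)C)[C@@H](O[Si](C)(C)C(C)(C)C)[C@@H]2C)O1
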